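**Retrosynthetic overview** (benzofuran locants: O1, C2, C3, C3a, C4–C7, C7a)
1. The dihydrofuran ring is opened at the O1–C7a enol-ether bond (vinylogous-ester transposition). This leads back to a 4-allyl-5-isopropoxy-4-methoxycyclohexa-2,5-dienone carrying the C3–C2(OH)Ar chain on C3a.
2. The carbocycle is cut at C4–C5 and C3a–C7a: a nickel-catalysed [4+2] insertion of a terminal alkyne (C3a≡C4–H) into the acyl–C(sp3) bond of a squarate-derived cyclobutenone that supplies C5–C6–C7–C7a.
3. Enabling feature: C5(OMe)(allyl)–C6(=O)–C7H=C7a(–O1) is a 1,3-dioxygenated four-carbon segment ending in an oxygenated quaternary carbon. These are the four ring carbons of a 4-hydroxy-3-alkoxycyclobut-2-enone; C4 is an unsubstituted CH and C3a carries the only carbon branch, which is the pattern of a terminal alkyne.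
4. C5 is set on the four-membered ring by asymmetric allylboration of the semisquarate ketone and carried through the C–C cleavage with retention. C2/C3 come from an anti-selective allenylzinc propargylation of 3,4-dimethoxybenzaldehyde.
5. Ring order: six-membered carbocycle (step 7), then dihydrofuran (step 8).

Key step: step 7

Assumption: the palladium/zinc propargylation is taken to proceed with net inversion at the propargylic carbon (anti SN2′ palladation, retentive transfer to zinc, syn SE2′ addition), so (S)-but-3-yn-2-ol is the required antipode; the antipode of the allylboration catalyst that gives (R)-4 is to be fixed in a scouting run.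

**Step 1**
Reactants: 1 diisopropyl squarate
Product: 3 3-isopropoxycyclobut-3-ene-1,2-dione, via hydroxy enone 2 (not isolated)
Conditions: LiAlH(OtBu)3 (1.05 equiv), THF, −78 → −20 °C; then conc. HCl (cat.), CH2Cl2, rt
Reagents that add atoms: none
Why: 1,2-reduction of one vinylogous-ester carbonyl by the hindered hydride, then acid-promoted loss of isopropanol from the vinylogous hemiacetal, is the standard conversion of a squarate diester into a 3-alkoxycyclobutenedione; no stereocenter remains.

**Step 2**
Reactants: 3 3-isopropoxycyclobut-3-ene-1,2-dione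
Product: 4 (4R)-4-allyl-4-hydroxy-3-isopropoxycyclobut-2-en-1-one
Conditions: allyldiisopropoxyborane (1.5 equiv), (S)-3,3'-dibromo-1,1'-bi-2-naphthol (15 mol %), toluene–PhCF3 3:1, −35 °C; aqueous work-up
Reagents that add atoms: allyldiisopropoxyborane, C=CCB(OC(C)C)OC(C)C
Why: chiral-diol-catalysed asymmetric allylboration of a ketone through a closed six-membered transition state; only the carbonyl next to the alkoxy-bearing carbon should react because the other one is a deactivated vinylogous ester, and the future C5 centre is set here under catalyst control.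

**Step 3**
Reactants: 4 (4R)-4-allyl-4-hydroxy-3-isopropoxycyclobut-2-en-1-one
Product: 5 (4R)-4-allyl-3-isopropoxy-4-methoxycyclobut-2-en-1-one
Conditions: MeI (10 equiv), Ag2O (3 equiv), MeCN, rt, dark
Reagents that add atoms: iodomethane, CI
Why: silver-oxide-mediated O-methylation of the tertiary carbinol under non-basic conditions should avoid oxyanion-triggered opening of the four-membered ring; the stereocenter is not involved.

**Step 4**
Reactants: 6 (S)-but-3-yn-2-ol
Product: 7 (S)-but-3-yn-2-yl methanesulfonate
Conditions: MsCl, Et3N, CH2Cl2, −78 → 0 °C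
Reagents that add atoms: methanesulfonyl chloride, CS(=O)(=O)Cl
Why: O-sulfonylation leaves the C–O bond intact, so the configuration is retained.

**Step 5**
Reactants: 7 (S)-but-3-yn-2-yl methanesulfonate; 8 3,4-dimethoxybenzaldehyde
Product: 10 (1R,2R)-1-(3,4-dimethoxyphenyl)-2-methylbut-3-yn-1-ol, via allenyl(ethyl)zinc 9 (not isolated)
Conditions: Pd(OAc)2 (5 mol %), PPh3 (5 mol %), Et2Zn (3 equiv), 7 (1.5 equiv), THF, −78 → −20 °C; aq. NH4Cl
Reagents that add atoms: none
Why: allenylmetal propargylation: anti SN2′ oxidative addition of the mesylate to zerovalent palladium and transfer to zinc give a configurationally defined allenylzinc, which adds SE2′ to the aldehyde through a cyclic transition state; the anti C2/C3 relationship follows from the aryl group lying away from the allenyl methyl group, and the absolute configuration from chirality transfer from 7.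

**Step 6**
Reactants: 10 (1R,2R)-1-(3,4-dimethoxyphenyl)-2-methylbut-3-yn-1-ol
Product: 11 triethyl{[(1R,2R)-1-(3,4-dimethoxyphenyl)-2-methylbut-3-yn-1-yl]oxy}silane
Conditions: TESCl, imidazole, DMF, 0 °C → rt
Reagents that add atoms: chlorotriethylsilane, CC[Si](CC)(CC)Cl
Why: routine silylation of the secondary alcohol masks the hydroxyl for the nickel step and comes off under the mild acid of step 8; no stereocenter is touched.

**Step 7**
Reactants: 5 (4R)-4-allyl-3-isopropoxy-4-methoxycyclobut-2-en-1-one; 11 triethyl{[(1R,2R)-1-(3,4-dimethoxyphenyl)-2-methylbut-3-yn-1-yl]oxy}silane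
Product: 12 (4S)-4-allyl-2-[(1R,2R)-1-(3,4-dimethoxyphenyl)-1-(triethylsilyloxy)propan-2-yl]-5-isopropoxy-4-methoxycyclohexa-2,5-dien-1-one
Conditions: Ni(cod)2 (10 mol %), THF, 0 °C → rt, 11 (1.5 equiv) added over 2 h
Reagents that add atoms: none
Why: Proposed new method: zerovalent nickel should add oxidatively into the strained acyl–C(sp3) bond of 5 to give a five-membered acylnickel metallacycle (the σ-bound form of an η4-vinylketene complex); the alkyne should then insert with its unsubstituted terminus into the bond between nickel and the quaternary carbon, and acyl–vinyl reductive elimination should release the dienone. The closest known reactions are the Ni(cod)2-catalysed benzannulation of cyclobutenones with alkynes to phenols, which must stop here at the cyclohexa-2,5-dienone because the former ring carbon 4 is quaternary, and the nickel-catalysed [4+2] insertion of alkynes into cyclobutanones. The six-membered ring is closed as a formal [4+2] of the four cyclobutenone carbons with the two alkyne carbons, by migratory insertion followed by reductive elimination from a seven-membered nickelacycle. No new stereocenter is formed: the quaternary carbon is carried over with retention because the cleaved C–C(acyl) bond is replaced by the new C–C(vinyl) bond on the metal, all three elementary steps being stereoretentive; the descriptor changes from (R) in 5 to (S) in 12 only through a change of CIP ranks, and the side-chain centres are spectators. The step needs regioselectivity (terminal CH to the quaternary carbon, branched alkyne carbon to the acyl carbon) and chemoselectivity over alkyne oligomerisation, β-hydride loss and thermal vinylketene–allyl [2+2] capture. The first is secured by the steric contrast between the alkyne termini at the congested nickel-bound quaternary carbon, the others by working at or below room temperature with slow addition of 11.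

**Step 8**
Reactants: 12 (4S)-4-allyl-2-[(1R,2R)-1-(3,4-dimethoxyphenyl)-1-(triethylsilyloxy)propan-2-yl]-5-isopropoxy-4-methoxycyclohexa-2,5-dien-1-one
Product: 14 (2R,3R,5S)-5-allyl-2-(3,4-dimethoxyphenyl)-5-methoxy-3-methyl-2,3-dihydro-1-benzofuran-6(5H)-one, via hydroxy dienone 13 (not isolated)
Conditions: PPTS (0.2 equiv), MeOH, 0 °C → rt (no heating)
Reagents that add atoms: none
Why: acid-catalysed methanolysis of the silyl ether frees the benzylic hydroxyl, which adds 5-exo-trig to the dienone carbonyl; loss of water gives a 1,3-dioxygenated allyl cation that is hydrolysed at the isopropoxy terminus (intramolecular vinylogous transesterification), which moves the carbonyl to C6 and closes the dihydrofuran without breaking any bond to C2, C3 or C5.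

**Compound list**
1 | diisopropyl squarate (3,4-diisopropoxycyclobut-3-ene-1,2-dione) | CC(C)OC1=C(OC(C)C)C(=O)C1=O | starting material
2 | 4-hydroxy-2,3-diisopropoxycyclobut-2-en-1-one (racemic) | CC(C)OC1=C(OC(C)C)C(O)C1=O | intermediate (not isolated)
3 | 3-isopropoxycyclobut-3-ene-1,2-dione | CC(C)OC1=CC(=O)C1=O | intermediate
4 | (4R)-4-allyl-4-hydroxy-3-isopropoxycyclobut-2-en-1-one | C=CC[C@]1(O)C(=O)C=C1OC(C)C | intermediate
5 | (4R)-4-allyl-3-isopropoxy-4-methoxycyclobut-2-en-1-one | C=CC[C@]1(OC)C(=O)C=C1OC(C)C | intermediate
6 | (S)-but-3-yn-2-ol | C#C[C@H](C)O | starting material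
7 | (S)-but-3-yn-2-yl methanesulfonate | C#C[C@H](C)OS(C)(=O)=O | intermediate
8 | 3,4-dimethoxybenzaldehyde | COc1ccc(C=O)cc1OC | starting material
9 | (M)-buta-1,2-dien-1-yl(ethyl)zinc | CC[Zn]C([H])=[C@]=C([H])C | intermediate (not isolated)
10 | (1R,2R)-1-(3,4-dimethoxyphenyl)-2-methylbut-3-yn-1-ol | O[C@@H](c1ccc(OC)c(OC)c1)[C@@H](C#C)C | intermediate
11 | triethyl{[(1R,2R)-1-(3,4-dimethoxyphenyl)-2-methylbut-3-yn-1-yl]oxy}silane | CC[Si](CC)(CC)O[C@@H](c1ccc(OC)c(OC)c1)[C@@H](C#C)C | intermediate
12 | (4S)-4-allyl-2-[(1R,2R)-1-(3,4-dimethoxyphenyl)-1-(triethylsilyloxy)propan-2-yl]-5-isopropoxy-4-methoxycyclohexa-2,5-dien-1-one | C=CC[C@]1(OC)C=C(C(=O)C=C1OC(C)C)[C@@H](C)[C@@H](O[Si](CC)(CC)CC)c1ccc(OC)c(OC)c1 | intermediate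
13 | (4S)-4-allyl-2-[(1R,2R)-1-(3,4-dimethoxyphenyl)-1-hydroxypropan-2-yl]-5-isopropoxy-4-methoxycyclohexa-2,5-dien-1-one | C=CC[C@]1(OC)C=C(C(=O)C=C1OC(C)C)[C@@H](C)[C@@H](O)c1ccc(OC)c(OC)c1 | intermediate (not isolated)
14 | (2R,3R,5S)-5-allyl-2-(3,4-dimethoxyphenyl)-5-methoxy-3-methyl-2,3-dihydro-1-benzofuran-6(5H)-one | C=CC[C@]1(OC)C=C2C(=CC1=O)O[C@@H](c1ccc(OC)c(OC)c1)[C@@H]2C | target

**Step count and risks**
Total step count: 8. Longest linear sequence: 5 steps (steps 1, 2, 3, 7, 8; the alkyne branch, steps 4, 5, 6, 7, 8, is equally long).

Steps most likely to fail: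

1. Step 7 (Proposed new method). What may go wrong: oligomerisation of the terminal alkyne at zerovalent nickel faster than insertion; insertion with the opposite regiochemistry; escape of a free planar vinylketene, with loss of the C5 configuration and capture by the allyl group; or β-hydride loss from the nickel-bound quaternary carbon. Fallback with known chemistry (stepwise Moore route), setting out from alkyne 11 and semisquarate 3. Lithiation of 11 (n-BuLi, THF, −78 °C) and addition of the acetylide to the ketone carbonyl of 3 should give 4-alkynyl-4-hydroxy-3-isopropoxycyclobut-2-en-1-one F1. Heating in toluene (110 °C) should bring about the Moore rearrangement (electrocyclic opening to the alkynyl vinylketene, ring closure, hydrogen transfer) to 2-isopropoxy-5-alkyl-1,4-benzoquinone F2. C4–C5 is then made in the addition and C3a–C7a in the ring expansion. Allylboration of the quinone carbonyl next to the isopropoxy-bearing carbon, under chiral-diol catalysis as in step 2, with whichever enantiomer of the diol delivers the (S) configuration at C5, should give para-quinol F3, with C5 under catalyst control and the C5 epimer removed by chromatography if needed. O-Methylation (MeI, Ag2O, MeCN) comes back to the route at 12.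

2. Step 2. What may go wrong: uncatalysed background allylboration of the very electrophilic dione and weak facial discrimination of the flat four-membered ring, leading to low enantiomeric purity. Fallback, setting out from 3: allylmagnesium bromide (THF, −78 °C) should give racemic carbinol F4, which is resolved by preparative supercritical-fluid chromatography on a chiral stationary phase; the (R) enantiomer is 4, where the route is rejoined.

3. Step 5. What may go wrong: insufficient anti selectivity with the electron-rich aromatic aldehyde and partial racemisation of the allenylzinc before addition. Fallback, setting out from 8. Brown (E)-crotylboration with (E)-crotyldiisopinocampheylborane (antipode chosen for the (1R,2R) product; THF, −78 °C; then NaOH, H2O2) should give anti homoallylic alcohol F5 through a closed chair transition state. Silylation (TESCl, imidazole, DMF) gives silyl ether F6. Ozonolysis (O3, CH2Cl2, −78 °C; PPh3) gives aldehyde F7. Ohira–Bestmann homologation (dimethyl (1-diazo-2-oxopropyl)phosphonate, K2CO3, MeOH, 0 °C) comes back to the route at 11.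

**Further compounds**
F1 | step 7 | 4-[(3R,4R)-4-(3,4-dimethoxyphenyl)-3-methyl-4-(triethylsilyloxy)but-1-yn-1-yl]-4-hydroxy-3-isopropoxycyclobut-2-en-1-one (both epimers at the ring carbinol carbon) | CC(C)OC1=CC(=O)C1(O)C#C[C@@H](C)[C@@H](O[Si](CC)(CC)CC)c1ccc(OC)c(OC)c1
F2 | step 7 | 2-[(1R,2R)-1-(3,4-dimethoxyphenyl)-1-(triethylsilyloxy)propan-2-yl]-5-isopropoxycyclohexa-2,5-diene-1,4-dione | CC(C)OC1=CC(=O)C(=CC1=O)[C@@H](C)[C@@H](O[Si](CC)(CC)CC)c1ccc(OC)c(OC)c1
F3 | step 7 | (4S)-4-allyl-2-[(1R,2R)-1-(3,4-dimethoxyphenyl)-1-(triethylsilyloxy)propan-2-yl]-4-hydroxy-5-isopropoxycyclohexa-2,5-dien-1-one | C=CC[C@]1(O)C=C(C(=O)C=C1OC(C)C)[C@@H](C)[C@@H](O[Si](CC)(CC)CC)c1ccc(OC)c(OC)c1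
F4 | step 2 | rac-4-allyl-4-hydroxy-3-isopropoxycyclobut-2-en-1-one | C=CCC1(O)C(=O)C=C1OC(C)C
F5 | step 5 | (1R,2R)-1-(3,4-dimethoxyphenyl)-2-methylbut-3-en-1-ol | O[C@@H](c1ccc(OC)c(OC)c1)[C@@H](C=C)C
F6 | step 5 | triethyl{[(1R,2R)-1-(3,4-dimethoxyphenyl)-2-methylbut-3-en-1-yl]oxy}silane | CC[Si](CC)(CC)O[C@@H](c1ccc(OC)c(OC)c1)[C@@H](C=C)C
F7 | step 5 | (2S,3R)-3-(3,4-dimethoxyphenyl)-2-methyl-3-(triethylsilyloxy)propanal | CC[Si](CC)(CC)O[C@@H](c1ccc(OC)c(OC)c1)[C@@H](C=O)C
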